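**Retrosynthetic overview**

1. The two hydroxyls of the target (C1–OH on ring A, C2'–OH on ring B) are taken back to one O–CH2–O bridge, giving 1,2,3,4,8,10-hexabromo-6H-dibenzo[d,g][1,3,6]trioxocine.
2. The C6–O–C1' diaryl ether bond of that trioxocine is cut by intramolecular SNAr: the C6 phenoxide of 3,5-dibromo-2-[(pentabromophenoxy)methoxy]phenol displaces an ortho bromide of its own pentabromophenyl ring.
3. That phenol comes from Baeyer–Villiger oxidation of the matching benzaldehyde, itself made by O-alkylation of 3,5-dibromosalicylaldehyde with chloromethyl pentabromophenyl ether (from pentabromophenol through its methylthiomethyl ether).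
4. Feature on which the plan rests: ring B is a perbrominated phenol ring whose two carbons ortho to the C2' oxygen (C1' and C3') are equivalent, and the C1 and C2' oxygens flank the C6–O–C1' link closely enough to share one CH2, so the tethered C6 oxygen can reach only those two carbons.
5. Ring order: rings A and B are bought intact; the only ring made is the temporary eight-membered trioxocine, closed in step 4 and opened in step 5.

Key step: step 4

Remark: locants are those of the target (ring A: C1 OH, C2 and C4 Br, C6 O-aryl; ring B: C1' O-aryl, C2' OH, C3'–C6' Br), and the aryl chloromethyl ether is assumed to tolerate evaporation of the volatile by-products and to be used crude.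

**Route**

Step 1
Reactants: 1 pentabromophenol; 2 chloromethyl methyl sulfide
Product: 3 1,2,3,4,5-pentabromo-6-[(methylsulfanyl)methoxy]benzene (pentabromophenyl methylthiomethyl ether)
Conditions: K2CO3, NaI (cat.), DMF, rt → 50 °C
Reagents that add atoms: none
Why: Williamson etherification, in which the acidic, fully substituted phenol is deprotonated by K2CO3 and its oxygen, the only nucleophilic site left on the ring, is alkylated by the α-chloro sulfide that NaI turns into the more reactive iodide (Finkelstein exchange).

Step 2
Reactants: 3 1,2,3,4,5-pentabromo-6-[(methylsulfanyl)methoxy]benzene; 4 3,5-dibromosalicylaldehyde (3,5-dibromo-2-hydroxybenzaldehyde)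
Product: 6 3,5-dibromo-2-[(pentabromophenoxy)methoxy]benzaldehyde, via chloromethyl pentabromophenyl ether 5 (not isolated)
Conditions: SO2Cl2, CH2Cl2, 0 °C → rt, evaporate; then 4, K2CO3, DMF, 0 °C → rt
Reagents that add atoms: none
Why: Chlorinolysis of an O,S-acetal, in which SO2Cl2 chlorinates sulfur and the chlorosulfonium salt collapses to the α-chloro ether and volatile MeSCl, followed by Williamson etherification of the phenoxide of 4 at the activated CH2–Cl carbon, the perbrominated ring offering no site for electrophilic chlorination.

Step 3
Reactants: 6 3,5-dibromo-2-[(pentabromophenoxy)methoxy]benzaldehyde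
Product: 8 3,5-dibromo-2-[(pentabromophenoxy)methoxy]phenol, via aryl formate 7 (not isolated)
Conditions: mCPBA, CH2Cl2, 40 °C; then HCl (cat.), MeOH/THF, 0 °C → rt
Reagents that add atoms: 3-chloroperoxybenzoic acid (mCPBA), OOC(=O)c1cccc(Cl)c1
Why: Baeyer–Villiger (Dakin-type) oxidation, in which the aryl group carrying the ortho alkoxy oxygen should migrate in preference to hydride in the Criegee adduct, followed by acid-catalysed transesterification of the aryl formate with methanol, which leaves the diaryl formal intact and keeps the new phenol protonated so that it cannot attack the acetal carbon.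

Step 4
Reactants: 8 3,5-dibromo-2-[(pentabromophenoxy)methoxy]phenol
Product: 9 1,2,3,4,8,10-hexabromo-6H-dibenzo[d,g][1,3,6]trioxocine (methylene acetal of the target; O5–CH2–O7 bridge, O12 the diaryl ether oxygen)
Conditions: Cs2CO3, NMP (0.005 M, slow addition), 90 °C, dark
Reagents that add atoms: none
Why: Cs2CO3 converts the C6–OH into a caesium phenoxide, which adds to C1' of ring B to give a Meisenheimer adduct whose charge sits on C2', C4' and C6' and is stabilised inductively by the four remaining bromines, and loss of bromide restores the arene (addition–elimination SNAr). The closest known reaction type is the base-induced intramolecular displacement of an ortho halogen of a perhalogenated ring by a tethered phenoxide, as in the closure of ortho-hydroxy polyhalodiphenyl ethers to dibenzodioxins. The eight-membered trioxocine ring closes by attack of the tethered oxygen on a ring carbon with the departing bromide exocyclic; the two fused arenes and three ring oxygens keep transannular strain low, and slow addition at high dilution suppresses intermolecular substitution. No stereocentre is formed. Site selectivity among the five C–Br bonds is required and is secured by the O–CH2–O tether, which lets the C6 oxygen reach only C1' and C3', two carbons made equivalent by the symmetry of the pentabromophenoxy group, while the same tether keeps the C1 oxygen from displacing a second bromine. Chemoselectivity for the ring carbon over the acetal carbon (five-membered closure with loss of pentabromophenoxide) is not secured by the substrate and is the main risk of the step.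

Step 5
Reactants: 9 1,2,3,4,8,10-hexabromo-6H-dibenzo[d,g][1,3,6]trioxocine
Product: 10 2,4-dibromo-6-(2,3,4,5-tetrabromo-6-hydroxyphenoxy)phenol (target)
Conditions: BCl3, CH2Cl2, −78 °C → rt; then H2O
Reagents that add atoms: none
Why: Lewis-acid cleavage of a methylene acetal as used for methylenedioxyarenes, in which BCl3 binds an acetal oxygen, chloride opens the O–CH2 bond to an aryloxyborane and an aryl chloromethyl ether, and water hydrolyses both to the two phenols and formaldehyde, while the diaryl ether and C–Br bonds are inert and the acidic medium keeps either phenol from displacing an ortho bromine.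

**Compound list**

1 | pentabromophenol | Oc1c(Br)c(Br)c(Br)c(Br)c1Br | starting material
2 | chloromethyl methyl sulfide | CSCCl | starting material
3 | 1,2,3,4,5-pentabromo-6-[(methylsulfanyl)methoxy]benzene | CSCOc1c(Br)c(Br)c(Br)c(Br)c1Br | intermediate
4 | 3,5-dibromosalicylaldehyde | O=Cc1cc(Br)cc(Br)c1O | starting material
5 | chloromethyl pentabromophenyl ether (1,2,3,4,5-pentabromo-6-(chloromethoxy)benzene) | ClCOc1c(Br)c(Br)c(Br)c(Br)c1Br | intermediate
6 | 3,5-dibromo-2-[(pentabromophenoxy)methoxy]benzaldehyde | O=Cc1cc(Br)cc(Br)c1OCOc1c(Br)c(Br)c(Br)c(Br)c1Br | intermediate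
7 | 3,5-dibromo-2-[(pentabromophenoxy)methoxy]phenyl formate | O=COc1cc(Br)cc(Br)c1OCOc1c(Br)c(Br)c(Br)c(Br)c1Br | intermediate
8 | 3,5-dibromo-2-[(pentabromophenoxy)methoxy]phenol | Oc1cc(Br)cc(Br)c1OCOc1c(Br)c(Br)c(Br)c(Br)c1Br | intermediate
9 | 1,2,3,4,8,10-hexabromo-6H-dibenzo[d,g][1,3,6]trioxocine | Brc1cc(Br)c2OCOc3c(Br)c(Br)c(Br)c(Br)c3Oc2c1 | intermediate
10 | 2,4-dibromo-6-(2,3,4,5-tetrabromo-6-hydroxyphenoxy)phenol | Oc1c(Br)cc(Br)cc1Oc1c(O)c(Br)c(Br)c(Br)c1Br | target

**Step count**

Total steps: 5 (three to the key-step precursor, the key step, one after it).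
Longest linear sequence: 5 steps (1 → 3 → 6 → 8 → 9 → 10).

**Steps most likely to fail**

Step 4. The phenoxide may attack the acetal carbon instead of ring B, closing a five-membered ring and expelling pentabromophenoxide, which destroys the tether. This could outrun the slower eight-membered attack on a ring activated only by bromine. Ipso attack at C2' (Smiles-type aryl transfer) and intermolecular substitution are lesser competitors. The fallback keeps the tether but makes fluoride the nucleofuge at C1', so that ring attack should proceed at much lower temperature and at one carbon only. It sets out from 2 and 4, with commercial 2-fluorophenol (Oc1ccccc1F) in place of 1, and returns to the route at 9. 2-Fluorophenol would be perbrominated (Br2, Fe powder cat., 1,2-dichloroethane, reflux) to 2,3,4,5-tetrabromo-6-fluorophenol F1. Alkylation with 2 (K2CO3, NaI, DMF) should give 2,3,4,5-tetrabromo-6-fluorophenyl methylthiomethyl ether F2, and SO2Cl2 should convert this into chloromethyl 2,3,4,5-tetrabromo-6-fluorophenyl ether F3. Etherification of 4 (K2CO3, DMF) would give 3,5-dibromo-2-[(2,3,4,5-tetrabromo-6-fluorophenoxy)methoxy]benzaldehyde F4. Oxidation with mCPBA would lead through 3,5-dibromo-2-[(2,3,4,5-tetrabromo-6-fluorophenoxy)methoxy]phenyl formate F5 to 3,5-dibromo-2-[(2,3,4,5-tetrabromo-6-fluorophenoxy)methoxy]phenol F6 after HCl/MeOH. Treatment of F6 with Cs2CO3 in dilute NMP at rt → 50 °C should then displace fluoride, the standard case of phenoxide SNAr, and give 9.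

Step 3. Hydride instead of aryl migration in the Criegee adduct would give the benzoic acid. This is possible because the ring is electron-poor and the alkoxy group, flanked by two ortho substituents, is twisted out of conjugation; slow peracid addition is a second concern. The fallback introduces the C6 oxygen from nitrogen instead of from a formyl group. It sets out from 5 (generated from 3 as in step 2) and returns at 8. Commercial 2,4-dibromo-6-nitrophenol (Oc1c(Br)cc(Br)cc1[N+](=O)[O-]) would be alkylated with 5 (K2CO3, DMF) to 1,5-dibromo-3-nitro-2-[(pentabromophenoxy)methoxy]benzene F7. Reduction with iron powder in AcOH/EtOH at 60 °C, which spares aryl bromides, should give 3,5-dibromo-2-[(pentabromophenoxy)methoxy]aniline F8. Diazotisation (t-BuONO, HBF4·OEt2, THF, −10 °C) would give 3,5-dibromo-2-[(pentabromophenoxy)methoxy]benzenediazonium tetrafluoroborate F9. Hydroxydediazoniation (Cu2O, excess Cu(NO3)2, H2O, rt) should then give 8.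

Step 5. Opening of the formal may stall because both acetal oxygens are poor Lewis bases on electron-poor rings. Any basic work-up would also let the C1 phenoxide displace the C6' bromine and close a dibenzodioxin ring. The fallback replaces the boron halide cleavage by acid-promoted transthioacetalisation: from 9, 1,2-ethanedithiol and BF3·OEt2 in CH2Cl2 at rt should transfer the CH2 unit to sulfur as 1,3-dithiolane and release 10 directly under non-basic conditions, with no new intermediate.

**Further compounds**

F1 | step 4 | 2,3,4,5-tetrabromo-6-fluorophenol | Oc1c(F)c(Br)c(Br)c(Br)c1Br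
F2 | step 4 | 2,3,4,5-tetrabromo-6-fluorophenyl methylthiomethyl ether | CSCOc1c(F)c(Br)c(Br)c(Br)c1Br
F3 | step 4 | chloromethyl 2,3,4,5-tetrabromo-6-fluorophenyl ether | ClCOc1c(F)c(Br)c(Br)c(Br)c1Br
F4 | step 4 | 3,5-dibromo-2-[(2,3,4,5-tetrabromo-6-fluorophenoxy)methoxy]benzaldehyde | O=Cc1cc(Br)cc(Br)c1OCOc1c(F)c(Br)c(Br)c(Br)c1Br
F5 | step 4 | 3,5-dibromo-2-[(2,3,4,5-tetrabromo-6-fluorophenoxy)methoxy]phenyl formate | O=COc1cc(Br)cc(Br)c1OCOc1c(F)c(Br)c(Br)c(Br)c1Br
F6 | step 4 | 3,5-dibromo-2-[(2,3,4,5-tetrabromo-6-fluorophenoxy)methoxy]phenol | Oc1cc(Br)cc(Br)c1OCOc1c(F)c(Br)c(Br)c(Br)c1Br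
F7 | step 3 | 1,5-dibromo-3-nitro-2-[(pentabromophenoxy)methoxy]benzene | [O-][N+](=O)c1cc(Br)cc(Br)c1OCOc1c(Br)c(Br)c(Br)c(Br)c1Br
F8 | step 3 | 3,5-dibromo-2-[(pentabromophenoxy)methoxy]aniline | Nc1cc(Br)cc(Br)c1OCOc1c(Br)c(Br)c(Br)c(Br)c1Br
F9 | step 3 | 3,5-dibromo-2-[(pentabromophenoxy)methoxy]benzenediazonium tetrafluoroborate | N#[N+]c1cc(Br)cc(Br)c1OCOc1c(Br)c(Br)c(Br)c(Br)c1Br.F[B-](F)(F)F
F0 | step 5 | none | none
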